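I decide to keep the books on coupling partner rather than on substrate, since one tris adduct costs 3 partners and each recipe charges fewer per substrate.

| flask | substrate | coupling partner | remark | time |
|---|---|---|---|---|
| elm | 0.20 M | 1.50 equiv | a single well-mixed tank run continuously and read at steady state, 20.0 h in it on average |  |
| ash | 0.20 M | 1.50 equiv | a single well-mixed tank run continuously and read at steady state, 4.0 h in it on average |  |
| maple | 0.20 M | 1.50 equiv | a closed flask charged with all of it at once and left for 4.0 h | 4.0 h |
| oak | 0.20 M (fed, over 2.00 h) | 1.50 equiv | all but substrate at the start; substrate goes in evenly over 2.00 h, the run ends at 4.0 h | 4.0 h |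

    coupling partner + first product → double product (k1 = 0.0011 M⁻¹ s⁻¹)
    substrate + first product → side product (k2 = 3.9 × 10⁻⁵ M⁻¹ s⁻¹)
    coupling partner ⇌ dormant form (K3 = 0.31, k3 = 1.6 × 10⁻⁴ s⁻¹)
    substrate + coupling partner → first product (k4 = 5.2 × 10⁻⁴ M⁻¹ s⁻¹)
    coupling partner + double product → tris adduct (k5 = 0.0013 M⁻¹ s⁻¹)

1. the set-up with the highest amount of tris adduct at the outlet or at the end, in percent of the substrate put in ("none" if the first two lie within 2 percentage points) (elm / ash / maple / oak / none)
2. amount of tris adduct at the outlet or at the end, in percent of the substrate put in, elm
3. amount of tris adduct at the outlet or at the end, in percent of the substrate put in, ash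
4. amount of tris adduct at the outlet or at the end, in percent of the substrate put in, maple
5. amount of tris adduct at the outlet or at the end, in percent of the substrate put in, oak

- a species is counted by the substrate in it: one side product counts as two
- the stated concentrations are those of everything mixed, before any reaction; amounts are the same in each set-up
- the feed brings no volume worth counting
- run time (maple): 4.0 h

**The ledger.** As a fraction of the substrate charge, each partner stands free, dormant, or spent: one in each first product, two in each double product, 3 in each tris adduct, and one in each side product, which holds two substrates. Coupling partner is thus the limiting reagent for tris adduct.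

**The ceiling.** Closing the books with the whole charge spent on tris adduct gives 50.0 % of the substrate. I call this the partner ceiling: the partner charged per substrate divided by 3, or the whole substrate charge if that is less.

**The approach.** Dormant form parks 23.7 % of the unspent partner at balance, about a quarter, but in oak, a closed run, that balance relaxes with a half-life of 0.285 h, shorter than the run, so for oak I count this as delay rather than loss. In maple as charged, substrate's half-life of 1.2 h is longer than first product's 0.58 h and double product's 0.49 h, so partner moves on to tris adduct while substrate waits. I commit to one number, the ceiling, and to one ranking: elm comes nearest it, since its average stay of 20.0 h exceeds the 4.0 h of ash's average stay and of the maple and oak runs, though elm differs from maple and oak in its vessel as well.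

**The forecast.** It names elm, with 29 % for elm, 16.5 % for ash, 20 % for maple and 15 % for oak, on the ground that “The 20 h tank gets by far the most exposure to the coupling partner”. These numbers are its own, and each lies below my ceiling.

**The result.** The simulation gives elm at 30.6 %, then maple at 19.7 %, ash at 16.9 % and oak at 15.4 %, each inside the forecast's range. Elm's reading is 61.2 % of the ceiling.

**More partner.** Oak reads 30.8 % of the same ceiling at 4.00 h and 65.2 % of it at 40.0 h, where tris adduct is 32.6 %. The neighbouring flask is oak with 6.00 equiv of coupling partner. Its charge divided by 3 is 2.00 equiv, so substrate now caps the ceiling at 100 %. At 4.00 h it reads 87.1 % of tris adduct, with 40.9 % of its own partner charge still free and 4.28 % of the substrate left.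

The numbers stand for no real mixture; the result is computed.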